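**Retrosynthetic overview**
- The target is a 2,3-trans-3,4-trans flavan-3-ol (rings A, B, C) whose C4 carries the resorcinol ring (ring D) of a piceatannol unit. The last operations are removal of six silyl groups, attachment of the catechol ring (ring E) as an (E)-styryl group by Suzuki–Miyaura coupling at a ring-D bromide, and cleavage of a C3 benzoate.
- Ring C is the only ring that is built. C2–C3 and C4–C4a are closed together in a cationic [4+2] (oxa-Povarov) reaction of an O-aryl oxocarbenium ion with an (E)-β-aryl enol benzoate under a chiral Brønsted acid, which should set C2, C3 and C4 at once.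
- Enabling feature: O1 is an aryl ether oxygen on C8a next to the benzylic C2, so C4a=C8a–O1(+)=C2 is a latent 2-oxadiene whose terminus C4a is para to the C7 oxygen. C3–O/C4–ring D is an enol ester whose ring D has oxygens ortho and para to the C4-bound carbon and so stabilises the C4 cation.
- Precursors: an O-aryl O-pivaloyl acetal from 4-silyloxybenzaldehyde (ring B, C2) and 3-silyloxyphenol (ring A, O1); an (E)-enol benzoate from 5-bromoresorcinol (ring D, C3, C4); an (E)-styrylboronate from protected protocatechualdehyde (ring E).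
- Ring order: rings A, B, D and E are bought as benzenes; ring C is formed in step 8.

Key step: step 8

Abbreviations: TBS = tert-butyldimethylsilyl, TBSO = tert-butyldimethylsilyloxy, Bpin = 4,4,5,5-tetramethyl-1,3,2-dioxaborolan-2-yl, Piv = pivaloyl.
Assumption: the sense of induction of the chiral acid in step 8 cannot be predicted; the enantiomer used is taken to be the one that delivers 16.
Assumption: the target defines no stereoaxis, so rotation about the C4–ring D bond is treated as not giving separable isomers.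
Assumption: 12 is taken as commercial; otherwise it is one silylation from 3,4-dihydroxybenzaldehyde.

**Step 1**
Reactants: 1 4-(TBSO)benzaldehyde; 2 3-(TBSO)phenol
Product: 4 [3-(TBSO)phenoxy][4-(TBSO)phenyl]methyl pivalate (racemic), via α-chlorobenzyl pivalate 3 (not isolated)
Conditions: pivaloyl chloride, ZnCl2 (2 mol%), CH2Cl2, 0 °C; then 2, Cs2CO3, MeCN, −20 °C to rt
Reagents that add atoms: pivaloyl chloride, CC(C)(C)C(=O)Cl
Why: Aromatic aldehydes add acyl chlorides under ZnCl2 catalysis to give α-chloroalkyl esters, and O-alkylation of a caesium phenoxide by such an ester is the standard way to acyloxyalkyl aryl ethers; the bulky pivalate should suppress acyl transfer, and the racemic acetal carbon becomes planar in step 8.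

**Step 2**
Reactants: 5 5-bromobenzene-1,3-diol
Product: 7 2-bromo-4,6-dihydroxybenzaldehyde, via aryl iminium chloride 6 (not isolated)
Conditions: POCl3, DMF, MeCN, 0 °C to rt; then H2O, 50 °C
Reagents that add atoms: N,N-dimethylformamide, CN(C)C=O; water, O
Why: Vilsmeier–Haack formylation of a 5-substituted resorcinol should go para to one hydroxyl and ortho to the other, next to the 5-substituent (as with 5-alkylresorcinols), and the iminium salt is hydrolysed on warming in water.

**Step 3**
Reactants: 7 2-bromo-4,6-dihydroxybenzaldehyde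
Product: 8 2-bromo-4,6-bis(TBSO)benzaldehyde
Conditions: TBSCl, imidazole, DMF, rt
Reagents that add atoms: tert-butyldimethylsilyl chloride, CC(C)(C)[Si](C)(C)Cl
Why: Imidazole-mediated silylation of both phenols gives donor ethers that should survive acid, amide base and palladium catalysis and fall off together at the end.

**Step 4**
Reactants: 8 2-bromo-4,6-bis(TBSO)benzaldehyde
Product: 9 (E)-2-{2-[2-bromo-4,6-bis(TBSO)phenyl]vinyl}-4,4,5,5-tetramethyl-1,3,2-dioxaborolane
Conditions: CH2(Bpin)2, lithium 2,2,6,6-tetramethylpiperidide (LiTMP), THF, 0 °C; then 8, −78 °C to rt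
Reagents that add atoms: bis[(pinacolato)boryl]methane, CC1(C)OB(CB2OC(C)(C)C(C)(C)O2)OC1(C)C
Why: Boron–Wittig olefination, in which the lithiated geminal bis(boronate) adds to the aldehyde and syn-elimination of boron and oxygen gives the (E)-alkenylboronate, with the aryl bromide inert at −78 °C.

**Step 5**
Reactants: 9 (E)-alkenyl pinacol boronate
Product: 10 (E)-2-[2-bromo-4,6-bis(TBSO)phenyl]vinylboronic acid
Conditions: NaIO4, NH4OAc, acetone/H2O, rt
Reagents that add atoms: water, O
Why: Periodate cleavage of the released pinacol drives hydrolysis of the boronic ester under buffered near-neutral conditions that spare the aryl silyl ethers, which a fluoride route to the trifluoroborate would not.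

**Step 6**
Reactants: 10 (E)-alkenylboronic acid
Product: 11 (E)-2-[2-bromo-4,6-bis(TBSO)phenyl]vinyl benzoate
Conditions: PhCO2H, Cu(OAc)2 (20 mol%), DMAP, 4 Å molecular sieves, O2 (1 atm), CH2Cl2, rt
Reagents that add atoms: benzoic acid, O=C(O)c1ccccc1
Why: Chan–Lam–Evans enol esterification, in which transmetalation of the alkenylboron to divalent copper, carboxylate binding, oxidation and C–O reductive elimination give the enol ester with retention of the (E) geometry, while the aryl bromide does not react with copper at room temperature.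

**Step 7**
Reactants: 12 3,4-bis(TBSO)benzaldehyde
Product: 13 (E)-2-{2-[3,4-bis(TBSO)phenyl]vinyl}-4,4,5,5-tetramethyl-1,3,2-dioxaborolane
Conditions: CH2(Bpin)2, lithium 2,2,6,6-tetramethylpiperidide (LiTMP), THF, 0 °C; then 12, −78 °C to rt
Reagents that add atoms: bis[(pinacolato)boryl]methane, CC1(C)OB(CB2OC(C)(C)C(C)(C)O2)OC1(C)C
Why: The same boron–Wittig olefination as in step 4, which is (E)-selective for aromatic aldehydes.

**Step 8**
Reactants: 4 [3-(TBSO)phenoxy][4-(TBSO)phenyl]methyl pivalate; 11 (E)-2-[2-bromo-4,6-bis(TBSO)phenyl]vinyl benzoate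
Product: 16 (2R,3S,4S)-4-[2-bromo-4,6-bis(TBSO)phenyl]-7-(TBSO)-2-[4-(TBSO)phenyl]chroman-3-yl benzoate, via oxocarbenium ion 14 (not isolated), via benzylic cation 15 (not isolated)
Conditions: 3,3'-bis(2,4,6-triisopropylphenyl)-1,1'-binaphthyl-2,2'-diyl N-(trifluoromethylsulfonyl)phosphoramide (10 mol%, enantiomer giving the (2R,3S,4S) product), 4 Å molecular sieves, toluene, −40 °C
Reagents that add atoms: none
Why: Proposed new method: the strong chiral acid protonates the pivalate carbonyl of 4 and pivalic acid leaves (a carboxylate is a far better leaving group than the aryloxide, so only the O-aryl oxocarbenium ion 14 forms), and 14 stays paired with the chiral phosphoramide anion; the closest known reaction types are the Lewis-acid-promoted oxa-Povarov reaction of aryl oxocarbenium ions with styrenes and the chiral-phosphoric-acid-catalysed Povarov reaction of N-aryl iminium ions, together with chiral-anion control of oxocarbenium ions in Prins-type additions. The enol benzoate attacks C2 of 14 with its oxygen-bearing carbon (C3), because the cation left at C4 is benzylic with silyloxy groups ortho and para whereas the benzoyloxy oxygen is only a weak donor, and this gives cation 15 (in equilibrium with its bridged benzoxonium form). Ring C then closes by a 6-endo Friedel–Crafts attack of the ring-A carbon para to the silyloxy group (the future C4a) on C4, and loss of the proton restores the arene and returns the acid. C2 is set by the anion, which shields one face of the oxocarbenium ion; C3 is set relative to C2 by the (E)-alkene reacting in the compact chair-like [4+2] arrangement with ring D endo and the benzoate exo (the course trans-anethole takes in Povarov reactions); C4 is set by closure anti to the C3 benzoate with all three substituents equatorial, the most stable 2,3-trans-3,4-trans isomer. The step needs attack at the enol alkene and not at a second alkene (secured by the bromide that stands in for the styryl group), attack through C3 and not C4 (secured by the resorcinol-type ring D), and closure para and not ortho to the ring-A silyloxy group (secured by the crowding of the carbon between the two oxygens).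

**Step 9**
Reactants: 16 chroman-3-yl benzoate
Product: 17 (2R,3S,4S)-4-[2-bromo-4,6-bis(TBSO)phenyl]-7-(TBSO)-2-[4-(TBSO)phenyl]chroman-3-ol
Conditions: i-Bu2AlH, CH2Cl2, −78 °C; aqueous potassium sodium tartrate
Reagents that add atoms: none
Why: Reductive cleavage of the hindered benzoate by the aluminium hydride at low temperature should leave the aryl silyl ethers, the aryl bromide and the three non-enolisable stereocentres untouched.

**Step 10**
Reactants: 17 bromo chroman-3-ol; 13 (E)-styryl pinacol boronate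
Product: 18 (2R,3S,4S)-4-{2,4-bis(TBSO)-6-[(E)-3,4-bis(TBSO)styryl]phenyl}-7-(TBSO)-2-[4-(TBSO)phenyl]chroman-3-ol
Conditions: Pd(OAc)2 (5 mol%), SPhos (2-dicyclohexylphosphino-2',6'-dimethoxybiphenyl, 10 mol%), K3PO4·H2O, toluene, 80 °C
Reagents that add atoms: none
Why: Suzuki–Miyaura coupling in which the bulky electron-rich biarylphosphine lets zerovalent palladium insert into the ortho-substituted aryl bromide, and transmetalation and reductive elimination keep the (E) geometry of the alkenylboronate.

**Step 11**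
Reactants: 18 hexasilyl ether
Product: 19 (2R,3S,4S)-4-{2-[(E)-2-(3,4-dihydroxyphenyl)vinyl]-4,6-dihydroxyphenyl}-2-(4-hydroxyphenyl)chroman-3,7-diol (CNP0170061.1)
Conditions: HF·pyridine, pyridine, THF, 0 °C to rt, argon
Reagents that add atoms: none
Why: Fluoride cleaves all six aryl O–Si bonds under buffered, non-basic and non-oxidising conditions, so the stilbene double bond, the acid-labile C4–aryl bond and the base-labile C2 centre should not be endangered.

**Compound list**
1 | 4-(tert-butyldimethylsilyloxy)benzaldehyde | CC(C)(C)[Si](C)(C)Oc1ccc(C=O)cc1 | starting material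
2 | 3-(tert-butyldimethylsilyloxy)phenol | CC(C)(C)[Si](C)(C)Oc1cccc(O)c1 | starting material
3 | chloro[4-(TBSO)phenyl]methyl pivalate (racemic) | CC(C)(C)C(=O)OC(Cl)c1ccc(O[Si](C)(C)C(C)(C)C)cc1 | intermediate
4 | [3-(TBSO)phenoxy][4-(TBSO)phenyl]methyl pivalate (racemic) | CC(C)(C)C(=O)OC(Oc1cccc(O[Si](C)(C)C(C)(C)C)c1)c1ccc(O[Si](C)(C)C(C)(C)C)cc1 | intermediate
5 | 5-bromobenzene-1,3-diol | Oc1cc(O)cc(Br)c1 | starting material
6 | N-[(2-bromo-4,6-dihydroxyphenyl)methylidene]-N-methylmethanaminium chloride | C[N+](C)=Cc1c(O)cc(O)cc1Br.[Cl-] | intermediate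
7 | 2-bromo-4,6-dihydroxybenzaldehyde | O=Cc1c(O)cc(O)cc1Br | intermediate
8 | 2-bromo-4,6-bis(TBSO)benzaldehyde | O=Cc1c(O[Si](C)(C)C(C)(C)C)cc(O[Si](C)(C)C(C)(C)C)cc1Br | intermediate
9 | (E)-2-{2-[2-bromo-4,6-bis(TBSO)phenyl]vinyl}-4,4,5,5-tetramethyl-1,3,2-dioxaborolane | CC1(C)OB(/C=C/c2c(O[Si](C)(C)C(C)(C)C)cc(O[Si](C)(C)C(C)(C)C)cc2Br)OC1(C)C | intermediate
10 | (E)-2-[2-bromo-4,6-bis(TBSO)phenyl]vinylboronic acid | OB(O)/C=C/c1c(O[Si](C)(C)C(C)(C)C)cc(O[Si](C)(C)C(C)(C)C)cc1Br | intermediate
11 | (E)-2-[2-bromo-4,6-bis(TBSO)phenyl]vinyl benzoate | O=C(O/C=C/c1c(O[Si](C)(C)C(C)(C)C)cc(O[Si](C)(C)C(C)(C)C)cc1Br)c1ccccc1 | intermediate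
12 | 3,4-bis(tert-butyldimethylsilyloxy)benzaldehyde | O=Cc1ccc(O[Si](C)(C)C(C)(C)C)c(O[Si](C)(C)C(C)(C)C)c1 | starting material
13 | (E)-2-{2-[3,4-bis(TBSO)phenyl]vinyl}-4,4,5,5-tetramethyl-1,3,2-dioxaborolane | CC1(C)OB(/C=C/c2ccc(O[Si](C)(C)C(C)(C)C)c(O[Si](C)(C)C(C)(C)C)c2)OC1(C)C | intermediate
14 | (E)-[4-(TBSO)benzylidene][3-(TBSO)phenyl]oxonium (ion pair with the phosphoramide anion) | CC(C)(C)[Si](C)(C)Oc1ccc(/C=[O+]/c2cccc(O[Si](C)(C)C(C)(C)C)c2)cc1 | intermediate
15 | (2S,3R)-2-(benzoyloxy)-1-[2-bromo-4,6-bis(TBSO)phenyl]-3-[3-(TBSO)phenoxy]-3-[4-(TBSO)phenyl]propan-1-ylium (C2 R and C3 S in chroman numbering) | CC(C)(C)[Si](C)(C)Oc1ccc(cc1)[C@@H](Oc1cccc(O[Si](C)(C)C(C)(C)C)c1)[C@@H](OC(=O)c1ccccc1)[CH+]c1c(O[Si](C)(C)C(C)(C)C)cc(O[Si](C)(C)C(C)(C)C)cc1Br | intermediate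
16 | (2R,3S,4S)-4-[2-bromo-4,6-bis(TBSO)phenyl]-7-(TBSO)-2-[4-(TBSO)phenyl]chroman-3-yl benzoate | CC(C)(C)[Si](C)(C)Oc1ccc([C@H]2Oc3cc(O[Si](C)(C)C(C)(C)C)ccc3[C@@H](c3c(O[Si](C)(C)C(C)(C)C)cc(O[Si](C)(C)C(C)(C)C)cc3Br)[C@@H]2OC(=O)c2ccccc2)cc1 | intermediate
17 | (2R,3S,4S)-4-[2-bromo-4,6-bis(TBSO)phenyl]-7-(TBSO)-2-[4-(TBSO)phenyl]chroman-3-ol | CC(C)(C)[Si](C)(C)Oc1ccc([C@H]2Oc3cc(O[Si](C)(C)C(C)(C)C)ccc3[C@@H](c3c(O[Si](C)(C)C(C)(C)C)cc(O[Si](C)(C)C(C)(C)C)cc3Br)[C@@H]2O)cc1 | intermediate
18 | (2R,3S,4S)-4-{2,4-bis(TBSO)-6-[(E)-3,4-bis(TBSO)styryl]phenyl}-7-(TBSO)-2-[4-(TBSO)phenyl]chroman-3-ol | CC(C)(C)[Si](C)(C)Oc1ccc([C@H]2Oc3cc(O[Si](C)(C)C(C)(C)C)ccc3[C@@H](c3c(O[Si](C)(C)C(C)(C)C)cc(O[Si](C)(C)C(C)(C)C)cc3/C=C/c3ccc(O[Si](C)(C)C(C)(C)C)c(O[Si](C)(C)C(C)(C)C)c3)[C@@H]2O)cc1 | intermediate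
19 | (2R,3S,4S)-4-{2-[(E)-2-(3,4-dihydroxyphenyl)vinyl]-4,6-dihydroxyphenyl}-2-(4-hydroxyphenyl)chroman-3,7-diol | Oc1ccc([C@H]2Oc3cc(O)ccc3[C@@H](c3c(O)cc(O)cc3/C=C/c3ccc(O)c(O)c3)[C@@H]2O)cc1 | target

**Step count and risks**
Total step count: 11.
Longest linear sequence: 9 steps (5 → 7 → 8 → 9 → 10 → 11 → 16 → 17 → 18 → 19; steps 2 to 6 and 8 to 11).

Steps most likely to fail:

1. Step 8 (Proposed new method).
   - What may go wrong: weak enantiofacial discrimination by the chiral anion, since the oxocarbenium ion offers no hydrogen-bond donor; Friedel–Crafts alkylation of the electron-rich arenes or acid-induced oligomerisation of the enol ester in place of the cycloaddition; loss of silyl groups from the cationic intermediates.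
   - Fallback (known chemistry; sets out from 10 and 4, comes back at 17): the boronic acid 10 is coupled under the conditions of step 6 with (R)-3,3,3-trifluoro-2-methoxy-2-phenylpropanoic acid in place of benzoic acid, to give the (E)-enol (R)-MTPA ester F1. F1 and 4 are combined with SnCl4 (1.1 equiv, CH2Cl2, −78 °C), the achiral Lewis-acid form of the oxa-Povarov reaction. This should give the two all-trans cycloadducts that differ in the absolute configuration of the chroman: the (2R,3S,4S) MTPA ester F2 and its (2S,3R,4R) diastereomer F3. Being diastereomers, they are separated by chromatography or crystallisation, and F2 is cleaved with i-Bu2AlH as in step 9 to give 17.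

2. Step 1.
   - What may go wrong: acyl transfer from the α-chloro ester to the phenoxide, C-alkylation in place of O-alkylation of the electron-rich phenoxide, silyl scrambling between phenoxides, and ionisation or hydrolysis of 4 during isolation.
   - Fallback (sets out from 1 and 2, comes back at 4): 1 is converted with HC(OMe)3 and catalytic TsOH in MeOH into the dimethyl acetal F4. Acetyl chloride (catalytic ZnCl2, CH2Cl2, 0 °C) exchanges one methoxy group for chloride to give the α-chlorobenzyl methyl ether F5, which is not isolated and alkylates the caesium phenoxide of 2 to give the mixed methyl aryl acetal F6. A second treatment with acetyl chloride removes the remaining, more basic methoxy group as methyl acetate to give the aryl α-chlorobenzyl ether F7, which is quenched in the flask with caesium pivalate to give 4. The ester is introduced last by a carboxylate, so acyl transfer to the phenoxide cannot occur.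

3. Step 10.
   - What may go wrong: slow oxidative addition at the hindered bromide, which leaves time for protodeboronation of 13, and partial cleavage of aryl silyl ethers by the hydrated phosphate base.
   - Fallback (sets out from 17 and 12, comes back at 18): 12 is methylenated with Ph3P=CH2 (from Ph3PCH3Br and NaN(SiMe3)2, THF, 0 °C) to give 3,4-bis(TBSO)styrene F8. F8 is joined to 17 by a Mizoroki–Heck reaction under anhydrous amine-base conditions (Pd(P(t-Bu)3)2, Cy2NMe, dioxane, 100 °C). This needs no boron reagent and no aqueous base, and should give the (E)-stilbene 18 by syn-insertion and syn-β-hydride elimination.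

**Further compounds**
F1 | step 8 | (E)-2-[2-bromo-4,6-bis(TBSO)phenyl]vinyl (R)-3,3,3-trifluoro-2-methoxy-2-phenylpropanoate | CO[C@@](C(=O)O/C=C/c1c(O[Si](C)(C)C(C)(C)C)cc(O[Si](C)(C)C(C)(C)C)cc1Br)(c1ccccc1)C(F)(F)F
F2 | step 8 | (2R,3S,4S)-4-[2-bromo-4,6-bis(TBSO)phenyl]-7-(TBSO)-2-[4-(TBSO)phenyl]chroman-3-yl (R)-3,3,3-trifluoro-2-methoxy-2-phenylpropanoate | CC(C)(C)[Si](C)(C)Oc1ccc([C@H]2Oc3cc(O[Si](C)(C)C(C)(C)C)ccc3[C@@H](c3c(O[Si](C)(C)C(C)(C)C)cc(O[Si](C)(C)C(C)(C)C)cc3Br)[C@@H]2OC(=O)[C@](OC)(c2ccccc2)C(F)(F)F)cc1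
F3 | step 8 | (2S,3R,4R)-4-[2-bromo-4,6-bis(TBSO)phenyl]-7-(TBSO)-2-[4-(TBSO)phenyl]chroman-3-yl (R)-3,3,3-trifluoro-2-methoxy-2-phenylpropanoate (diastereomer removed by separation) | CC(C)(C)[Si](C)(C)Oc1ccc([C@@H]2Oc3cc(O[Si](C)(C)C(C)(C)C)ccc3[C@H](c3c(O[Si](C)(C)C(C)(C)C)cc(O[Si](C)(C)C(C)(C)C)cc3Br)[C@H]2OC(=O)[C@](OC)(c2ccccc2)C(F)(F)F)cc1
F4 | step 1 | tert-butyl[4-(dimethoxymethyl)phenoxy]dimethylsilane | COC(OC)c1ccc(O[Si](C)(C)C(C)(C)C)cc1
F5 | step 1 | tert-butyl{4-[chloro(methoxy)methyl]phenoxy}dimethylsilane (racemic) | COC(Cl)c1ccc(O[Si](C)(C)C(C)(C)C)cc1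
F6 | step 1 | tert-butyl(3-{methoxy[4-(TBSO)phenyl]methoxy}phenoxy)dimethylsilane (racemic) | COC(Oc1cccc(O[Si](C)(C)C(C)(C)C)c1)c1ccc(O[Si](C)(C)C(C)(C)C)cc1
F7 | step 1 | tert-butyl(3-{chloro[4-(TBSO)phenyl]methoxy}phenoxy)dimethylsilane (racemic) | ClC(Oc1cccc(O[Si](C)(C)C(C)(C)C)c1)c1ccc(O[Si](C)(C)C(C)(C)C)cc1
F8 | step 10 | 3,4-bis(tert-butyldimethylsilyloxy)styrene | C=Cc1ccc(O[Si](C)(C)C(C)(C)C)c(O[Si](C)(C)C(C)(C)C)c1
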